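**Retrosynthetic overview**

1. Target 52 ⇐ desilylation and air oxidation of the tris-silyl hydroquinone macrocycle 50 ⇐ cis-semireduction of dienyne 49 ⇐ Sonogashira macrocyclisation (C18–C19, 29-membered ring) of seco-iodide 48.
2. 48 ⇐ Felkin Mukaiyama aldol (C14–C15) of methyl ketone 46 with iodo-enal 25; 46 ⇐ Nozaki–Hiyama–Kishi coupling and oxidation (C1–C2) of Z-vinyl iodide 44 with naphthaldehyde 19.
3. 44 ⇐ 2-methylpropane-1,3-diol by desymmetrising iridium crotylation (C4–C6 triad), cross-metathesis (C7=C8), vinylogous Mukaiyama aldol (C9, C11=C12) and Zhao olefination (Z C2=C3).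
4. 19 ⇐ chloranil + a 2-silyloxydiene (Diels–Alder builds the benzenoid ring), ortho-formylation, regioselective amidation with enynamide 9, reductive silylation.
5. Key step: 9 ⇐ furfural by carbene-triggered opening of the furan, which converts the ring into the Z C21=C22 alkene, the C19≡C20 alkyne and the C23 carbonyl. Ring order: benzenoid ring (step 6), ansa macrocycle (step 27), quinone (step 29).

Assumption: the structure is taken exactly as the SMILES encodes it (2Z, 7E, 11E, 17E, 19Z, 21Z; 4S, 5S, 6S, 9S, 15S, 16S; ansa carbons numbered C1 = aryl ketone carbon to C23 = amide carbon; naphthalene numbered with N on C2, Cl on C3, ansa ketone on C5), and the ligand and catalyst enantiomers named are those expected to give the drawn configuration.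

**Fragment A: enynamide 9 from furfural**

Step 1
Reactants: 1 furfural; 2 4-methylbenzenesulfonohydrazide
Product: 3 (E)-N'-(furan-2-ylmethylene)-4-methylbenzenesulfonohydrazide
Conditions: MeOH, rt
Reagents that add atoms: none
Why: Simple condensation of the aldehyde with the sulfonyl hydrazide gives the crystalline hydrazone (hydrazone formation).

Step 2
Reactants: 3 furfural tosylhydrazone
Product: 6 (Z)-pent-2-en-4-ynal, via hydrazone sodium salt 4 (not isolated), via 2-(diazomethyl)furan 5 (not isolated)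
Conditions: NaH, THF, 0 °C; evaporate; dry salt 120 → 250 °C, 0.05 mbar, trap −78 °C
Reagents that add atoms: none
Why: Bamford–Stevens decomposition gives the diazo compound, and loss of N2 gives 2-furylcarbene, which undergoes the known furylcarbene ring opening; the furan loses its aromaticity and its ring cis relationship becomes the Z C21=C22 alkene between the new aldehyde (C23) and the new terminal alkyne (C19≡C20).

Step 3
Reactants: 6 (Z)-pent-2-en-4-ynal
Product: 7 (Z)-pent-2-en-4-ynoic acid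
Conditions: NaClO2, NaH2PO4, 2-methylbut-2-ene, t-BuOH/H2O, 0 °C
Reagents that add atoms: sodium chlorite, [Na+].[O-]Cl=O
Why: Pinnick oxidation converts the enal to the acid under buffered conditions that do not isomerise the Z alkene.

Step 4
Reactants: 7 (Z)-pent-2-en-4-ynoic acid
Product: 9 (Z)-pent-2-en-4-ynamide, via mixed carbonic anhydride 8 (not isolated)
Conditions: iBuOCOCl, N-methylmorpholine, THF, −20 °C; then NH3 (0.5 M in dioxane), −20 → 0 °C
Reagents that add atoms: ammonia, N
Why: Low-temperature mixed-anhydride activation followed by ammonolysis gives the primary amide without Z to E isomerisation (mixed-anhydride amidation).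

**Fragment B: naphthaldehyde 19**

Step 5
Reactants: 10 3-methylbut-3-en-2-one
Product: 11 trimethyl[(3-methylbuta-1,3-dien-2-yl)oxy]silane
Conditions: Me3SiOTf, Et3N, Et2O, 0 °C
Reagents that add atoms: trimethylsilyl trifluoromethanesulfonate, C[Si](C)(C)OS(=O)(=O)C(F)(F)F
Why: Soft enolisation of the methyl ketone toward CH3 and O-silylation gives the 2-silyloxydiene (silyl enol ether formation).

Step 6
Reactants: 11 silyloxydiene; 12 chloranil
Product: 15 2,3-dichloro-6-hydroxy-7-methylnaphthalene-1,4-dione, via Diels–Alder adduct 13 (not isolated), via aryl trimethylsilyl ether 14 (not isolated)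
Conditions: PhMe, 80 °C; then Et3N, 0 °C → rt; then 1 M HCl, MeOH
Reagents that add atoms: none
Why: Diels–Alder addition of the electron-rich diene to a C=C of symmetric chloranil has no regiochemical issue, twofold E1cB loss of HCl aromatises the new ring, and acidic methanol cleaves the aryl silyl ether.

Step 7
Reactants: 15 2,3-dichloro-6-hydroxy-7-methylnaphthalene-1,4-dione
Product: 16 6,7-dichloro-2-hydroxy-3-methyl-5,8-dioxo-5,8-dihydronaphthalene-1-carbaldehyde
Conditions: hexamethylenetetramine, CF3CO2H, 85 °C; then H2O, 60 °C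
Reagents that add atoms: hexamethylenetetramine, C1N2CN3CN1CN(C2)C3; water, O
Why: Duff formylation attacks the only free position ortho to the phenol (the other ortho position carries the methyl group), and the acidic medium keeps all amine species protonated so the dichloroquinone is not aminated.

Step 8
Reactants: 16 formyl dichloroquinone; 9 (Z)-pent-2-en-4-ynamide
Product: 17 (Z)-N-(3-chloro-5-formyl-6-hydroxy-7-methyl-1,4-dioxo-1,4-dihydronaphthalen-2-yl)pent-2-en-4-ynamide
Conditions: Cs2CO3, DMF, 0 °C → rt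
Reagents that add atoms: none
Why: Proposed new method: the amidate nitrogen adds to C2 and chloride is expelled (addition–elimination on the vinylogous acid chloride); C2 is selected because the C6 phenoxide, para to C8a, deactivates C1=O and leaves C4=O to activate C2 as its Michael position, with the peri formyl group also shielding C3; the closest known reaction type is the amination of 2,3-dichloro-1,4-naphthoquinones by amines and imide anions.

Step 9
Reactants: 17 amidochloroquinone
Product: 19 (Z)-N-[1,4,6-tris(tert-butyldimethylsilyloxy)-3-chloro-5-formyl-7-methylnaphthalen-2-yl]pent-2-en-4-ynamide, via hydroquinone 18 (not isolated)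
Conditions: Na2S2O4, EtOAc/H2O, rt; then tBuMe2SiOTf, 2,6-lutidine, CH2Cl2, 0 °C
Reagents that add atoms: tert-butyldimethylsilyl trifluoromethanesulfonate, CC(C)(C)[Si](C)(C)OS(=O)(=O)C(F)(F)F
Why: Dithionite reduces the quinone and exhaustive O-silylation masks it (and the phenol) against the CrCl2 and zerovalent palladium used later (reductive silylation).

**Fragment C: iodo-enal 25**

Step 10
Reactants: 20 methyl (R)-3-hydroxy-2-methylpropanoate
Product: 21 methyl (R)-3-(tert-butyldimethylsilyloxy)-2-methylpropanoate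
Conditions: tBuMe2SiCl, imidazole, CH2Cl2, rt
Reagents that add atoms: tert-butyldimethylsilyl chloride, CC(C)(C)[Si](C)(C)Cl
Why: Standard silylation of the primary alcohol; the C16 stereocentre comes from the chiral pool.

Step 11
Reactants: 21 silyl ether ester
Product: 22 (R)-3-(tert-butyldimethylsilyloxy)-2-methylpropanal
Conditions: iBu2AlH, CH2Cl2, −78 °C; aq. KNaC4H4O6
Reagents that add atoms: none
Why: At −78 °C the tetrahedral aluminium hemiacetal is stable, so reduction stops at the aldehyde without epimerisation (partial ester reduction).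

Step 12
Reactants: 22 aldehyde
Product: 23 tert-butyl{[(S,E)-4-iodo-2-methylbut-3-en-1-yl]oxy}dimethylsilane
Conditions: CrCl2, CHI3, THF, 0 °C → rt
Reagents that add atoms: iodoform, IC(I)I
Why: Takai olefination gives the E-vinyl iodide (future E C17=C18) under non-basic conditions that leave the α-stereocentre intact.

Step 13
Reactants: 23 vinyl iodide silyl ether
Product: 24 (S,E)-4-iodo-2-methylbut-3-en-1-ol
Conditions: camphorsulfonic acid (cat.), MeOH, 0 °C
Reagents that add atoms: none
Why: Acid-catalysed methanolysis removes the primary silyl ether without touching the vinyl iodide (desilylation).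

Step 14
Reactants: 24 iodo alcohol
Product: 25 (S,E)-4-iodo-2-methylbut-3-enal
Conditions: Dess–Martin periodinane, NaHCO3, CH2Cl2, 0 °C; used at once
Reagents that add atoms: none
Why: Buffered Dess–Martin oxidation gives the configurationally labile β,γ-unsaturated aldehyde without conjugation or epimerisation when used immediately.

**Reagent for the vinylogous aldol**

Step 15
Reactants: 26 methyl (E)-2-methylbut-2-enoate
Product: 27 tert-butyl[(1-methoxy-2-methylbuta-1,3-dien-1-yl)oxy]dimethylsilane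
Conditions: LiN(iPr)2, DMPU, THF, −78 °C; tBuMe2SiCl
Reagents that add atoms: tert-butyldimethylsilyl chloride, CC(C)(C)[Si](C)(C)Cl
Why: γ-Deprotonation of the tiglate and O-silylation gives the silyl dienolate (vinylogous silyl ketene acetal formation).

**Main line**

Step 16
Reactants: 28 2-methylpropane-1,3-diol; 29 but-3-en-2-yl acetate
Product: 31 (2S,3S,4S)-2,4-dimethylhex-5-ene-1,3-diol, via (S)-3-hydroxy-2-methylpropanal 30 (not isolated)
Conditions: [Ir(cod)Cl]2 (2.5 mol%), (S)-SEGPHOS (5 mol%), 4-cyano-3-nitrobenzoic acid (10 mol%), Cs2CO3 (20 mol%), THF, 70 °C; 28 in threefold excess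
Reagents that add atoms: none
Why: Krische transfer-hydrogenative crotylation: reversible dehydrogenation of either enantiotopic CH2OH gives aldehyde 30, and the chiral σ-crotyl iridium adds through a chair transition state (anti C5/C6) on the ligand-defined face while Curtin–Hammett selection of the Felkin-matched aldehyde enantiomer sets C4 (syn C4/C5), so the symmetric diol is desymmetrised and C4, C5 and C6 are set together.

Step 17
Reactants: 31 triad diol
Product: 32 (2S,3S,4S)-2,4-dimethyl-1,3-bis(triethylsilyloxy)hex-5-ene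
Conditions: Et3SiCl, imidazole, DMF, rt
Reagents that add atoms: chlorotriethylsilane, CC[Si](Cl)(CC)CC
Why: Both hydroxyls are silylated in one operation (silyl ether formation).

Step 18
Reactants: 32 bis-silyl ether; 33 (E)-but-2-enal
Product: 34 (2E,4S,5S,6S)-4,6-dimethyl-5,7-bis(triethylsilyloxy)hept-2-enal
Conditions: second-generation Hoveyda–Grubbs catalyst RuCl2(H2IMes)(=CH-C6H4-2-OiPr) (5 mol%), CH2Cl2, 40 °C
Reagents that add atoms: none
Why: Cross-metathesis of the terminal alkene with excess crotonaldehyde gives the E-enal (E C7=C8) under thermodynamic control.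

Step 19
Reactants: 34 enal; 27 silyl dienolate
Product: 35 methyl (2E,5S,6E,8S,9S,10S)-5-hydroxy-2,8,10-trimethyl-9,11-bis(triethylsilyloxy)undeca-2,6-dienoate
Conditions: SiCl4, Denmark (S,S)-bisphosphoramide (5 mol%), iPr2NEt (cat.), CH2Cl2, −78 °C; aq. NaHCO3
Reagents that add atoms: none
Why: Denmark vinylogous Mukaiyama aldol: the phosphoramide-bound trichlorosilyl cation activates the enal and the dienolate adds through its γ-carbon with catalyst control of the C9 carbinol (S) and E geometry at C11=C12.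

Step 20
Reactants: 35 hydroxy ester
Product: 37 (3E,6S,7E,9S,10S,11S)-6-hydroxy-3,9,11-trimethyl-10,12-bis(triethylsilyloxy)dodeca-3,7-dien-2-one, via Weinreb amide 36 (not isolated)
Conditions: MeNH(OMe)·HCl, MeMgBr (5 equiv), THF, −10 → 0 °C
Reagents that add atoms: methylmagnesium bromide, C[Mg]Br
Why: The magnesium amide converts the ester in situ to the Weinreb amide, which takes up one MeMgBr and stops at the chelated adduct, giving the methyl ketone on work-up (one-pot Weinreb ketone synthesis).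

Step 21
Reactants: 37 hydroxy ketone
Product: 38 (3E,6S,7E,9S,10S,11S)-3,9,11-trimethyl-6,10,12-tris(triethylsilyloxy)dodeca-3,7-dien-2-one
Conditions: Et3SiCl, imidazole, DMF, 0 °C
Reagents that add atoms: chlorotriethylsilane, CC[Si](Cl)(CC)CC
Why: Silylation protects the C9 allylic alcohol before the oxidations that follow (silyl ether formation).

Step 22
Reactants: 38 tris-silyl ether
Product: 39 (2R,3S,4S,5E,7S,9E)-2,4,10-trimethyl-11-oxo-3,7-bis(triethylsilyloxy)dodeca-5,9-dienal
Conditions: (COCl)2, DMSO, CH2Cl2, −78 → −40 °C; Et3N, −78 → 0 °C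
Reagents that add atoms: none
Why: Under Swern conditions the chlorosulfonium salt cleaves the primary triethylsilyl ether selectively and oxidises it in the same operation, leaving the two secondary silyl ethers (direct Swern oxidation of a primary silyl ether).

Step 23
Reactants: 39 aldehyde; 40 ethyltriphenylphosphonium iodide
Product: 44 (3E,6S,7E,9S,10S,11S,12Z)-13-iodo-3,9,11-trimethyl-6,10-bis(triethylsilyloxy)tetradeca-3,7,12-trien-2-one, via ethylidenetriphenylphosphorane 41 (not isolated), via (1-iodoethyl)triphenylphosphonium iodide 42 (not isolated), via (1-iodoethylidene)triphenylphosphorane 43 (not isolated)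
Conditions: n-BuLi, THF, 0 °C; I2, −78 °C; NaN(SiMe3)2, −78 °C; then 39, −78 → −20 °C
Reagents that add atoms: iodine, II
Why: Stork–Zhao-type Wittig olefination with the α-iodo ylide gives the Z-2-iodoalkene (iodine cis to C4) and reacts with the aldehyde far faster than with the ketone.

Step 24
Reactants: 44 Z-vinyl iodide; 19 naphthaldehyde
Product: 45 naphthyl carbinol seco-amide (C1 epimers)
Conditions: CrCl2 (6 equiv), NiCl2 (2 mol%), DMSO/THF, rt
Reagents that add atoms: none
Why: Nozaki–Hiyama–Kishi coupling: the trisubstituted vinylchromium forms with retention of geometry and adds only to the aldehyde, tolerating the ketone, amide and terminal alkyne.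

Step 25
Reactants: 45 naphthyl carbinol
Product: 46 aryl ketone seco-amide
Conditions: Dess–Martin periodinane, NaHCO3, CH2Cl2, 0 °C
Reagents that add atoms: none
Why: Dess–Martin oxidation of the allylic and benzylic alcohol gives the aryl ketone, removes the C1 stereocentre and keeps the Z C2=C3 geometry.

Step 26
Reactants: 46 aryl ketone seco-amide; 25 (S,E)-4-iodo-2-methylbut-3-enal
Product: 48 (15S,16S)-aldol seco-iodide, via trimethylsilyl enol ether 47 (not isolated)
Conditions: Me3SiOTf, Et3N, CH2Cl2, −78 → 0 °C; then 25, BF3·OEt2, CH2Cl2, −78 °C; aq. NaHCO3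
Reagents that add atoms: none
Why: Mukaiyama aldol: only the methyl ketone can be enolised (the flanked aryl ketone has no α-hydrogen), and its silyl enol ether adds to the BF3-activated aldehyde through an open transition state under Felkin–Anh control (vinyl as large group), giving the 15,16-syn (15S) alcohol.

Step 27
Reactants: 48 seco-iodide
Product: 49 macrocyclic 17E-en-19-yne-21Z-ene lactam
Conditions: Pd(PPh3)4 (10 mol%), CuI (20 mol%), iPr2NH, THF (1 mM), rt
Reagents that add atoms: none
Why: Intramolecular Sonogashira coupling under high dilution joins the vinyl iodide and the terminal alkyne (C18–C19), closing the 29-membered ring with retention of the E C17=C18 geometry.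

Step 28
Reactants: 49 macrocyclic dienyne
Product: 50 macrocyclic 17E,19Z,21Z-triene lactam
Conditions: Zn dust activated by Cu(OAc)2 and AgNO3, MeOH/H2O, rt
Reagents that add atoms: none
Why: Boland-type zinc semireduction adds hydrogen cis only to the alkyne conjugated on both sides, giving the Z C19=C20 alkene and leaving the other alkenes and enones untouched.

Step 29
Reactants: 50 macrocyclic triene
Product: 52 target CNP0257532.2, via macrocyclic hydroquinone 51 (not isolated)
Conditions: HF·pyridine, pyridine, THF, 0 °C → rt; then air, pH 7 buffer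
Reagents that add atoms: none
Why: Fluoride removes the two triethylsilyl and three aryl silyl ethers, and the liberated amido-chloro-hydroquinone is oxidised by air to the quinone (global desilylation and autoxidation).

**Compound list**

1 | furfural | O=Cc1ccco1 | starting material
2 | 4-methylbenzenesulfonohydrazide | Cc1ccc(cc1)S(=O)(=O)NN | starting material
3 | (E)-N'-(furan-2-ylmethylene)-4-methylbenzenesulfonohydrazide | Cc1ccc(cc1)S(=O)(=O)N/N=C/c1ccco1 | intermediate
4 | sodium salt of 3 | [Na+].Cc1ccc(cc1)S(=O)(=O)[N-]/N=C/c1ccco1 | intermediate (not isolated)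
5 | 2-(diazomethyl)furan | [N-]=[N+]=Cc1ccco1 | intermediate (not isolated)
6 | (Z)-pent-2-en-4-ynal | C#C/C=C\C=O | intermediate
7 | (Z)-pent-2-en-4-ynoic acid | C#C/C=C\C(=O)O | intermediate
8 | isobutyl carbonic (Z)-pent-2-en-4-ynoic anhydride | C#C/C=C\C(=O)OC(=O)OCC(C)C | intermediate (not isolated)
9 | (Z)-pent-2-en-4-ynamide | C#C/C=C\C(N)=O | intermediate
10 | 3-methylbut-3-en-2-one | CC(=O)C(C)=C | starting material
11 | trimethyl[(3-methylbuta-1,3-dien-2-yl)oxy]silane | C=C(C)C(=C)O[Si](C)(C)C | intermediate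
12 | chloranil (2,3,5,6-tetrachloro-1,4-benzoquinone) | O=C1C(Cl)=C(Cl)C(=O)C(Cl)=C1Cl | starting material
13 | 2,3,4a,8a-tetrachloro-6-methyl-7-(trimethylsilyloxy)-4a,5,8,8a-tetrahydronaphthalene-1,4-dione (racemic cis-fused adduct; both stereocentres are destroyed in the same step) | O=C1C(Cl)=C(Cl)C(=O)C2(Cl)CC(O[Si](C)(C)C)=C(C)CC12Cl | intermediate (not isolated)
14 | 2,3-dichloro-6-methyl-7-(trimethylsilyloxy)naphthalene-1,4-dione | O=C1C(Cl)=C(Cl)C(=O)c2cc(O[Si](C)(C)C)c(C)cc12 | intermediate (not isolated)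
15 | 2,3-dichloro-6-hydroxy-7-methylnaphthalene-1,4-dione | O=C1C(Cl)=C(Cl)C(=O)c2cc(O)c(C)cc12 | intermediate
16 | 6,7-dichloro-2-hydroxy-3-methyl-5,8-dioxo-5,8-dihydronaphthalene-1-carbaldehyde | O=Cc1c(O)c(C)cc2C(=O)C(Cl)=C(Cl)C(=O)c12 | intermediate
17 | (Z)-N-(3-chloro-5-formyl-6-hydroxy-7-methyl-1,4-dioxo-1,4-dihydronaphthalen-2-yl)pent-2-en-4-ynamide | O=Cc1c(O)c(C)cc2C(=O)C(NC(=O)/C=C\C#C)=C(Cl)C(=O)c12 | intermediate
18 | (Z)-N-(3-chloro-5-formyl-1,4,6-trihydroxy-7-methylnaphthalen-2-yl)pent-2-en-4-ynamide | O=Cc1c(O)c(C)cc2c(O)c(NC(=O)/C=C\C#C)c(Cl)c(O)c12 | intermediate (not isolated)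
19 | (Z)-N-[1,4,6-tris(tert-butyldimethylsilyloxy)-3-chloro-5-formyl-7-methylnaphthalen-2-yl]pent-2-en-4-ynamide | O=Cc1c(O[Si](C)(C)C(C)(C)C)c(C)cc2c(O[Si](C)(C)C(C)(C)C)c(NC(=O)/C=C\C#C)c(Cl)c(O[Si](C)(C)C(C)(C)C)c12 | intermediate
20 | methyl (R)-3-hydroxy-2-methylpropanoate | OC[C@@H](C)C(=O)OC | starting material
21 | methyl (R)-3-(tert-butyldimethylsilyloxy)-2-methylpropanoate | CC(C)(C)[Si](C)(C)OC[C@@H](C)C(=O)OC | intermediate
22 | (R)-3-(tert-butyldimethylsilyloxy)-2-methylpropanal | CC(C)(C)[Si](C)(C)OC[C@@H](C)C=O | intermediate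
23 | tert-butyl{[(S,E)-4-iodo-2-methylbut-3-en-1-yl]oxy}dimethylsilane | CC(C)(C)[Si](C)(C)OC[C@@H](C)/C=C/I | intermediate
24 | (S,E)-4-iodo-2-methylbut-3-en-1-ol | OC[C@@H](C)/C=C/I | intermediate
25 | (S,E)-4-iodo-2-methylbut-3-enal | O=C[C@@H](C)/C=C/I | intermediate
26 | methyl (E)-2-methylbut-2-enoate (methyl tiglate) | C/C=C(\C)C(=O)OC | starting material
27 | tert-butyl[(1-methoxy-2-methylbuta-1,3-dien-1-yl)oxy]dimethylsilane (ketene acetal geometry not controlled and without consequence) | COC(O[Si](C)(C)C(C)(C)C)=C(C)C=C | intermediate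
28 | 2-methylpropane-1,3-diol | CC(CO)CO | starting material
29 | but-3-en-2-yl acetate (racemic) | CC(OC(C)=O)C=C | starting material
30 | (S)-3-hydroxy-2-methylpropanal | OC[C@H](C)C=O | intermediate (not isolated)
31 | (2S,3S,4S)-2,4-dimethylhex-5-ene-1,3-diol | OC[C@H](C)[C@@H](O)[C@@H](C)C=C | intermediate
32 | (2S,3S,4S)-2,4-dimethyl-1,3-bis(triethylsilyloxy)hex-5-ene | CC[Si](CC)(CC)OC[C@H](C)[C@@H](O[Si](CC)(CC)CC)[C@@H](C)C=C | intermediate
33 | (E)-but-2-enal | C/C=C/C=O | starting material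
34 | (2E,4S,5S,6S)-4,6-dimethyl-5,7-bis(triethylsilyloxy)hept-2-enal | CC[Si](CC)(CC)OC[C@H](C)[C@@H](O[Si](CC)(CC)CC)[C@@H](C)/C=C/C=O | intermediate
35 | methyl (2E,5S,6E,8S,9S,10S)-5-hydroxy-2,8,10-trimethyl-9,11-bis(triethylsilyloxy)undeca-2,6-dienoate | CC[Si](CC)(CC)OC[C@H](C)[C@@H](O[Si](CC)(CC)CC)[C@@H](C)/C=C/[C@@H](O)C/C=C(\C)C(=O)OC | intermediate
36 | N-methoxy-N-methylamide corresponding to ester 35 | CC[Si](CC)(CC)OC[C@H](C)[C@@H](O[Si](CC)(CC)CC)[C@@H](C)/C=C/[C@@H](O)C/C=C(\C)C(=O)N(C)OC | intermediate (not isolated)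
37 | (3E,6S,7E,9S,10S,11S)-6-hydroxy-3,9,11-trimethyl-10,12-bis(triethylsilyloxy)dodeca-3,7-dien-2-one | CC[Si](CC)(CC)OC[C@H](C)[C@@H](O[Si](CC)(CC)CC)[C@@H](C)/C=C/[C@@H](O)C/C=C(\C)C(C)=O | intermediate
38 | (3E,6S,7E,9S,10S,11S)-3,9,11-trimethyl-6,10,12-tris(triethylsilyloxy)dodeca-3,7-dien-2-one | CC[Si](CC)(CC)OC[C@H](C)[C@@H](O[Si](CC)(CC)CC)[C@@H](C)/C=C/[C@@H](O[Si](CC)(CC)CC)C/C=C(\C)C(C)=O | intermediate
39 | (2R,3S,4S,5E,7S,9E)-2,4,10-trimethyl-11-oxo-3,7-bis(triethylsilyloxy)dodeca-5,9-dienal | O=C[C@H](C)[C@@H](O[Si](CC)(CC)CC)[C@@H](C)/C=C/[C@@H](O[Si](CC)(CC)CC)C/C=C(\C)C(C)=O | intermediate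
40 | ethyltriphenylphosphonium iodide | CC[P+](c1ccccc1)(c1ccccc1)c1ccccc1.[I-] | starting material
41 | ethylidenetriphenylphosphorane | CC=P(c1ccccc1)(c1ccccc1)c1ccccc1 | intermediate (not isolated)
42 | (1-iodoethyl)triphenylphosphonium iodide | CC(I)[P+](c1ccccc1)(c1ccccc1)c1ccccc1.[I-] | intermediate (not isolated)
43 | (1-iodoethylidene)triphenylphosphorane | CC(I)=P(c1ccccc1)(c1ccccc1)c1ccccc1 | intermediate (not isolated)
44 | (3E,6S,7E,9S,10S,11S,12Z)-13-iodo-3,9,11-trimethyl-6,10-bis(triethylsilyloxy)tetradeca-3,7,12-trien-2-one (ansa C2–C14, iodine on C2) | C/C(I)=C/[C@H](C)[C@@H](O[Si](CC)(CC)CC)[C@@H](C)/C=C/[C@@H](O[Si](CC)(CC)CC)C/C=C(\C)C(C)=O | intermediate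
45 | naphthyl carbinol seco-amide: C1 carbinol (both epimers) linking naphthalene C5 of 19 to C2 of the chain of 44; Z C2=C3; C13 methyl ketone | C/C(C(O)c1c(O[Si](C)(C)C(C)(C)C)c(C)cc2c(O[Si](C)(C)C(C)(C)C)c(NC(=O)/C=C\C#C)c(Cl)c(O[Si](C)(C)C(C)(C)C)c12)=C/[C@H](C)[C@@H](O[Si](CC)(CC)CC)[C@@H](C)/C=C/[C@@H](O[Si](CC)(CC)CC)C/C=C(\C)C(C)=O | intermediate
46 | aryl ketone seco-amide: C1 ketone of 45 | C/C(C(=O)c1c(O[Si](C)(C)C(C)(C)C)c(C)cc2c(O[Si](C)(C)C(C)(C)C)c(NC(=O)/C=C\C#C)c(Cl)c(O[Si](C)(C)C(C)(C)C)c12)=C/[C@H](C)[C@@H](O[Si](CC)(CC)CC)[C@@H](C)/C=C/[C@@H](O[Si](CC)(CC)CC)C/C=C(\C)C(C)=O | intermediate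
47 | C13 trimethylsilyl enol ether of 46 | C/C(C(=O)c1c(O[Si](C)(C)C(C)(C)C)c(C)cc2c(O[Si](C)(C)C(C)(C)C)c(NC(=O)/C=C\C#C)c(Cl)c(O[Si](C)(C)C(C)(C)C)c12)=C/[C@H](C)[C@@H](O[Si](CC)(CC)CC)[C@@H](C)/C=C/[C@@H](O[Si](CC)(CC)CC)C/C=C(\C)C(=C)O[Si](C)(C)C | intermediate (not isolated)
48 | (15S,16S)-aldol seco-iodide: chain C1–C18 ending in the E-vinyl iodide, free C15 OH, terminal alkyne on the amide arm | C/C(C(=O)c1c(O[Si](C)(C)C(C)(C)C)c(C)cc2c(O[Si](C)(C)C(C)(C)C)c(NC(=O)/C=C\C#C)c(Cl)c(O[Si](C)(C)C(C)(C)C)c12)=C/[C@H](C)[C@@H](O[Si](CC)(CC)CC)[C@@H](C)/C=C/[C@@H](O[Si](CC)(CC)CC)C/C=C(\C)C(=O)C[C@H](O)[C@@H](C)/C=C/I | intermediate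
49 | 29-membered macrocyclic 17E-en-19-yne-21Z-ene lactam (C5 and C9 O-triethylsilyl, naphthalene tris-O-TBS) | C/C1=C/[C@H](C)[C@@H](O[Si](CC)(CC)CC)[C@@H](C)/C=C/[C@@H](O[Si](CC)(CC)CC)C/C=C(\C)C(=O)C[C@H](O)[C@@H](C)/C=C/C#C/C=C\C(=O)Nc2c(Cl)c(O[Si](C)(C)C(C)(C)C)c3c(C1=O)c(O[Si](C)(C)C(C)(C)C)c(C)cc3c2O[Si](C)(C)C(C)(C)C | intermediate
50 | macrocyclic 17E,19Z,21Z-triene lactam, otherwise as 49 | C/C1=C/[C@H](C)[C@@H](O[Si](CC)(CC)CC)[C@@H](C)/C=C/[C@@H](O[Si](CC)(CC)CC)C/C=C(\C)C(=O)C[C@H](O)[C@@H](C)/C=C/C=C\C=C/C(=O)Nc2c(Cl)c(O[Si](C)(C)C(C)(C)C)c3c(C1=O)c(O[Si](C)(C)C(C)(C)C)c(C)cc3c2O[Si](C)(C)C(C)(C)C | intermediate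
51 | fully desilylated hydroquinone form of the target | C/C1=C/[C@H](C)[C@@H](O)[C@@H](C)/C=C/[C@@H](O)C/C=C(\C)C(=O)C[C@H](O)[C@@H](C)/C=C/C=C\C=C/C(=O)Nc2c(Cl)c(O)c3c(C1=O)c(O)c(C)cc3c2O | intermediate (not isolated)
52 | target CNP0257532.2 | C/C1=C/[C@H](C)[C@@H](O)[C@@H](C)/C=C/[C@@H](O)C/C=C(\C)C(=O)C[C@H](O)[C@@H](C)/C=C/C=C\C=C/C(=O)NC2=C(Cl)C(=O)c3c(cc(C)c(O)c3C1=O)C2=O | target

**Totals and risks**

Total step count: 29. Longest linear sequence: 14 steps (steps 16–29, from 2-methylpropane-1,3-diol).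

The three steps most likely to fail:

Step 7, the Duff formylation of a phenol that is strongly deactivated by the quinone. The fallback sets out from 15 and avoids electrophilic substitution on the quinone. Reductive O-methylation (Na2S2O4; then Me2SO4, K2CO3, acetone) gives 2,3-dichloro-1,4,6-trimethoxy-7-methylnaphthalene F1. Rieche formylation (Cl2CHOMe, TiCl4, CH2Cl2, 0 °C) of the now electron-rich ring, ortho to the C6 methoxy group, gives 6,7-dichloro-2,5,8-trimethoxy-3-methylnaphthalene-1-carbaldehyde F2. BCl3 (CH2Cl2, −78 °C) cleaves the methyl ether ortho to the formyl group by chelation to give 6,7-dichloro-2-hydroxy-5,8-dimethoxy-3-methylnaphthalene-1-carbaldehyde F3. Oxidative demethylation with (NH4)2Ce(NO3)6 (MeCN/H2O, 0 °C) returns the quinone, and the fallback comes back to the route at 16.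

Step 8, the regioselective amidation of the dichloroquinone by a primary amide anion. The fallback sets out from 16 and separates C–N bond formation from acylation. Aqueous ammonia (EtOH, 0 °C; acidic work-up to free the aldehyde) gives 6-amino-7-chloro-2-hydroxy-3-methyl-5,8-dioxo-5,8-dihydronaphthalene-1-carbaldehyde F4, the classical amination of a 2,3-dichloronaphthoquinone, directed to the same carbon by the phenoxide. Reductive silylation (Na2S2O4; then tBuMe2SiOTf, 2,6-lutidine) gives 6-amino-2,5,8-tris(tert-butyldimethylsilyloxy)-7-chloro-3-methylnaphthalene-1-carbaldehyde F5, whose nitrogen is now a normal aniline. Acid 7 is converted with 1-chloro-N,N,2-trimethylprop-1-en-1-amine into (Z)-pent-2-en-4-ynoyl chloride F6, which acylates F5 (pyridine, CH2Cl2, −20 °C), and the fallback comes back to the route at 19.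

Step 16, the desymmetrising crotylation, where the catalyst fixes C5 and C6 reliably but the choice between the two enantiotopic CH2OH groups (C4) may be only moderate. The fallback sets out from 28 and fixes C4 first. Lipase-catalysed monoacetylation (vinyl acetate) gives (R)-3-hydroxy-2-methylpropyl acetate F7. The same iridium-catalysed crotylation with 29, now on a single remaining CH2OH and under pure catalyst control, gives (2S,3S,4S)-3-hydroxy-2,4-dimethylhex-5-en-1-yl acetate F8. Methanolysis (K2CO3, MeOH) brings the fallback back to the route at 31.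

**Further compounds**

F1 | step 7 | 2,3-dichloro-1,4,6-trimethoxy-7-methylnaphthalene | COc1cc2c(OC)c(Cl)c(Cl)c(OC)c2cc1C
F2 | step 7 | 6,7-dichloro-2,5,8-trimethoxy-3-methylnaphthalene-1-carbaldehyde | COc1c(C=O)c2c(OC)c(Cl)c(Cl)c(OC)c2cc1C
F3 | step 7 | 6,7-dichloro-2-hydroxy-5,8-dimethoxy-3-methylnaphthalene-1-carbaldehyde | Oc1c(C=O)c2c(OC)c(Cl)c(Cl)c(OC)c2cc1C
F4 | step 8 | 6-amino-7-chloro-2-hydroxy-3-methyl-5,8-dioxo-5,8-dihydronaphthalene-1-carbaldehyde | O=Cc1c(O)c(C)cc2C(=O)C(N)=C(Cl)C(=O)c12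
F5 | step 8 | 6-amino-2,5,8-tris(tert-butyldimethylsilyloxy)-7-chloro-3-methylnaphthalene-1-carbaldehyde | O=Cc1c(O[Si](C)(C)C(C)(C)C)c(C)cc2c(O[Si](C)(C)C(C)(C)C)c(N)c(Cl)c(O[Si](C)(C)C(C)(C)C)c12
F6 | step 8 | (Z)-pent-2-en-4-ynoyl chloride | C#C/C=C\C(Cl)=O
F7 | step 16 | (R)-3-hydroxy-2-methylpropyl acetate | CC(=O)OC[C@H](C)CO
F8 | step 16 | (2S,3S,4S)-3-hydroxy-2,4-dimethylhex-5-en-1-yl acetate | CC(=O)OC[C@H](C)[C@@H](O)[C@@H](C)C=C
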